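I reckon from the ends of the flasks and leave the clock out: larch and ash both read no starting material (0%, 0%) at 15.0 h, and the asked time is longer.

common to all: gas 62 mM (held)
- larch: starting material 0.17 M; second substrate 1 equiv; run made earlier
- ash: starting material 0.50 M; second substrate 1 equiv; run made earlier
- red: starting material 0.25 M; second substrate 2.00 equiv; time 25 h
- amber: starting material 0.25 M; second substrate 1.00 equiv; time 25 h

| run | time / h | starting material / % | target / % | cross product / % |
|---|---|---|---|---|
| larch | 1.33 | 46.9 | 12.1 | 40.9 |
| larch | 3.00 | 21.4 | 25.5 | 53.9 |
| larch | 6.00 | 5.2 | 37.6 | 58.0 |
| larch | 15.0 | 0 | 41.9 | 58.0 |
| ash | 4.00 | 6.9 | 13.7 | 79.5 |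
| ash | 8.00 | 0.8 | 17.6 | 81.5 |
| ash | 12.0 | 0.4 | 17.9 | 81.2 |
| ash | 15.0 | 0 | 18.9 | 82.1 |

(standard deviation of a reading: 0.3 percentage points)

- which of these there is most of at the end, counted by the starting material in it, red (starting material / target / cross product)
- which of these there is most of at the end, counted by the starting material in it, amber (starting material / target / cross product)
- final amount of the leader among these, as a percentage of the starting material charged, in red
- final amount of the leader among these, as a percentage of the starting material charged, in amber

At each end I take cross product over target and divide by the mean c(second substrate). I take that mean as the charge less half the cross product formed, counting one second substrate per cross product.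

larch: 11.5 M⁻¹
ash: 14.7 M⁻¹

A straight line in c(starting material) reaches 0.25 M at 12.3 M⁻¹. This is the split s, a selectivity factor: final cross product over target per molar of mean second substrate.

Since target is the starting material that did not become cross product, the definition becomes a quadratic:

b = 1/s + c(second substrate) + c(starting material)/2
cross product = b − sqrt(b·b − 2·c(second substrate)·c(starting material))

amber: b = 0.457 M, cross product 67.1%
red: b = 0.707 M, cross product 82.9%

The weak link is s in red. Larch and ash move both charges together, and amber keeps them equal, so the line serves amber. Red has amber's starting material but ash's c(second substrate), 0.500 M, so I also run it on the ash value: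

b = 0.693 M, cross product 85.3%

I commit to cross product leading in amber at 67.1% and in red between 82.9% and 85.3%.

The forecast names cross product in red at 84% and cross product in amber at 70%, on the ground that “Early on, cross product dominates because gas starts at zero”.

The flasks give cross product at 91.3% in red and cross product at 67.8% in amber.

    starting material + reagent → target (k = 0.140 M⁻¹ min⁻¹)
    starting material + second substrate → cross product (k = 0.0580 M⁻¹ min⁻¹)
    gas ⇌ reagent, rate k3*(csat - [reagent]) (kL = 0.0160 min⁻¹)
    second substrate + reagent → second product (k = 0.0880 M⁻¹ min⁻¹)

Amber stands beside my 67.1%, but red lies 6 percentage points above my upper figure. At 25.0 h red also holds 0.271 M of second product, a taker of second substrate that s does not count. For the neighbour of red charged with 0.500 equiv of second substrate, the same s gives b = 0.332 M and cross product 45.5%. That flask gives cross product at 39.8%, with target leading, and of the 0.125 M charged as second substrate, 0.0255 M has gone to second product at 25.0 h.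

The earlier runs and the new flask come from a simulation for an exercise; noise was put on by code.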